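## Retrosynthetic overview

- The A ring (acetophenone 1, joined to prenyl bromide 2 as ether 3) and the B ring (aldehyde 4) are bought; no carbocycle is built.
- Cα–Cβ disconnection: Claisen–Schmidt union of 3 and 4 (through aldol 5) gives chalcone 6.
- Key disconnection O1–C2: a chalcone-isomerase-like, catalyst-controlled enantioselective 6-endo oxa-Michael closure of 6 gives (2S)-flavanone 7. This is the only ring formed (the pyranone C ring) and the only stereocentre.
- C6–prenyl disconnection: a prenyltransferase-like O→C [1,3] prenyl shift converts 7 into target 8. The O-prenyl group first blocks the future 5-OH, so ring closure has one possible regiochemistry, and then supplies the C6 prenyl group.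

Assumption: 1 is bought as such; the catalyst pseudoenantiomer for step 3 is assigned by a test reaction and the facial sense is checked by CD on 7 (2S-flavanones: positive band near 330 nm, negative near 290 nm).

## Route

Step 1
Reactants: 1 2',6'-dihydroxy-4'-methoxyacetophenone; 2 prenyl bromide (1-bromo-3-methylbut-2-ene)
Product: 3 2'-hydroxy-4'-methoxy-6'-(3-methylbut-2-en-1-yloxy)acetophenone
Conditions: 2 (1.05 equiv), K2CO3 (1.5 equiv), acetone, reflux
Reagents that add atoms: none
Why: Williamson ether synthesis (phenoxide SN2 on a primary allylic bromide) in which the two OH groups of 1 are equivalent and, after the first alkylation, the remaining OH is locked in a hydrogen bond to the acetyl carbonyl, so the reaction stops at the mono-ether; no stereocentre is formed.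

Step 2
Reactants: 3 2'-hydroxy-4'-methoxy-6'-(3-methylbut-2-en-1-yloxy)acetophenone; 4 3,4,5-trimethoxybenzaldehyde
Product: 6 (2E)-1-[2-hydroxy-4-methoxy-6-(3-methylbut-2-en-1-yloxy)phenyl]-3-(3,4,5-trimethoxyphenyl)prop-2-en-1-one, via aldol adduct 5 (not isolated)
Conditions: KOH (50% aq, 10 equiv), EtOH, rt, 36 h; then cold 1 M HCl to pH 5
Reagents that add atoms: none
Why: Claisen–Schmidt condensation (crossed aldol with a non-enolisable aldehyde, then E1cB dehydration) gives the thermodynamic E-enone, which is held in strong base as the non-cyclising 2'-phenoxide while the prenyl ether is inert to base.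

Step 3
Reactants: 6 (2E)-1-[2-hydroxy-4-methoxy-6-(3-methylbut-2-en-1-yloxy)phenyl]-3-(3,4,5-trimethoxyphenyl)prop-2-en-1-one
Product: 7 (2S)-7-methoxy-5-(3-methylbut-2-en-1-yloxy)-2-(3,4,5-trimethoxyphenyl)-2,3-dihydro-4H-chromen-4-one
Conditions: quinidine- or quinine-derived N-[3,5-bis(trifluoromethyl)phenyl]-N'-(6'-methoxy-9-epi-cinchonan-9-yl)thiourea (10 mol%, the one pseudoenantiomer that leads to (2S)-7), PhMe (0.05 M), 0 °C → rt, stopped at about 90% conversion (chiral HPLC) by filtration through silica
Reagents that add atoms: none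
Why: Proposed new method: a direct catalytic enantioselective 6-endo-trig intramolecular oxa-Michael addition (the chalcone-isomerase reaction) on a chalcone with no activating 3-ester, in which the quinuclidine nitrogen deprotonates the acidic 2'-OH, the thiourea binds the s-cis enone carbonyl and the chiral ion pair closes on one face of Cβ to set C2 as S before C3 protonation; the 6'-alkoxy group twists the aryl ketone and speeds closure, the product has no phenol so its base-mediated reopening is slower than its formation and the run is stopped under kinetic control, and the closest known reactions are cinchona-alkaloid-catalysed cyclisations of o-hydroxyaryl enones to chromanones and cinchona-thiourea cyclisations of ester-activated 2'-hydroxychalcones.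

Step 4
Reactants: 7 (2S)-7-methoxy-5-(3-methylbut-2-en-1-yloxy)-2-(3,4,5-trimethoxyphenyl)-2,3-dihydro-4H-chromen-4-one
Product: 8 (2S)-5-hydroxy-7-methoxy-6-(3-methylbut-2-en-1-yl)-2-(3,4,5-trimethoxyphenyl)-2,3-dihydro-4H-chromen-4-one (artoflavanone)
Conditions: montmorillonite K10 (dried, 3 wt equiv), CH2Cl2, 0 °C → rt, 1–2 h
Reagents that add atoms: none
Why: Acid-clay-promoted formal [1,3] O→C prenyl shift of an aryl prenyl ether (contact-ion-pair, Friedel–Crafts-type recombination) in which acidic sites chelated between C4=O and O5 ionise the allylic C–O bond and the prenyl cation collapses through its primary terminus onto the adjacent C6, the only free ortho position, while the chelated 5-OH resists chroman formation and C2 is untouched and stays S.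

## Compound list

1 | 1-(2,6-dihydroxy-4-methoxyphenyl)ethan-1-one (2',6'-dihydroxy-4'-methoxyacetophenone) | CC(=O)c1c(O)cc(OC)cc1O | starting material
2 | 1-bromo-3-methylbut-2-ene (prenyl bromide) | CC(C)=CCBr | starting material
3 | 1-[2-hydroxy-4-methoxy-6-(3-methylbut-2-en-1-yloxy)phenyl]ethan-1-one | CC(=O)c1c(O)cc(OC)cc1OCC=C(C)C | intermediate
4 | 3,4,5-trimethoxybenzaldehyde | COc1cc(C=O)cc(OC)c1OC | starting material
5 | 3-hydroxy-1-[2-hydroxy-4-methoxy-6-(3-methylbut-2-en-1-yloxy)phenyl]-3-(3,4,5-trimethoxyphenyl)propan-1-one (racemic aldol adduct, not isolated) | COc1cc(O)c(C(=O)CC(O)c2cc(OC)c(OC)c(OC)c2)c(OCC=C(C)C)c1 | intermediate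
6 | (2E)-1-[2-hydroxy-4-methoxy-6-(3-methylbut-2-en-1-yloxy)phenyl]-3-(3,4,5-trimethoxyphenyl)prop-2-en-1-one | COc1cc(O)c(C(=O)/C=C/c2cc(OC)c(OC)c(OC)c2)c(OCC=C(C)C)c1 | intermediate
7 | (2S)-7-methoxy-5-(3-methylbut-2-en-1-yloxy)-2-(3,4,5-trimethoxyphenyl)-2,3-dihydro-4H-chromen-4-one | COc1cc2c(c(OCC=C(C)C)c1)C(=O)C[C@@H](c1cc(OC)c(OC)c(OC)c1)O2 | intermediate
8 | (2S)-5-hydroxy-7-methoxy-6-(3-methylbut-2-en-1-yl)-2-(3,4,5-trimethoxyphenyl)-2,3-dihydro-4H-chromen-4-one (artoflavanone) | COc1cc2c(c(O)c1CC=C(C)C)C(=O)C[C@@H](c1cc(OC)c(OC)c(OC)c1)O2 | target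

## Step count and risk

Total step count: 4. Longest linear sequence: 4 (1 → 3 → 6 → 7 → 8).

**Step 3 (most likely to fail).** The unactivated chalcone may close slowly or with modest ee, and the ee erodes if the reaction is allowed to equilibrate. The fallback sets out from 3 and comes back at 7, forming the stereocentre by C–C instead of C–O bond formation. Compound 3 is condensed with DMF dimethyl acetal (PhMe, 90 °C) to the enaminone (E)-3-(dimethylamino)-1-[2-hydroxy-4-methoxy-6-(3-methylbut-2-en-1-yloxy)phenyl]prop-2-en-1-one F1. This closes in warm acetic acid, with loss of dimethylamine, to the chromone 7-methoxy-5-(3-methylbut-2-en-1-yloxy)-4H-chromen-4-one F2. Rh(I)-catalysed asymmetric 1,4-addition of 3,4,5-trimethoxyphenylboronic acid (OB(O)c1cc(OC)c(OC)c(OC)c1) then gives 7. Conditions are [Rh(OH)(cod)]2 with an electron-poor MeO-BIPHEP-type bisphosphine of the enantiomer that delivers 2S, in PhMe–H2O at rt.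

**Step 4.** The prenyl cation may also reach C8, be lost altogether to give the free 5-hydroxyflavanone, or the product may close to a chroman. The fallback sets out from 7 and comes back at 8. The prenyl ether is cleaved (cat. Yb(OTf)3, MeNO2, rt, isoprene lost) to (2S)-5-hydroxy-7-methoxy-2-(3,4,5-trimethoxyphenyl)-2,3-dihydro-4H-chromen-4-one F3; the same phenol recovered as a by-product of step 4 can be pooled with it. Iodination directed by the free chelated 5-OH (BnMe3N+ ICl2−, CaCO3, CH2Cl2–MeOH, rt) gives (2S)-5-hydroxy-6-iodo-7-methoxy-2-(3,4,5-trimethoxyphenyl)-2,3-dihydro-4H-chromen-4-one F4. A base-free Stille coupling with tributyl(3-methylbut-2-en-1-yl)stannane (Pd(PPh3)4, DMF, 80 °C) then gives 8 without touching C2.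

**Step 1.** The electron-rich ambident phenoxide may C-prenylate or be alkylated twice. The fallback sets out from 1 and comes back at 3 by Mitsunobu etherification with 3-methylbut-2-en-1-ol (PPh3, DIAD, THF, 0 °C → rt). This never generates the free phenoxide, so it cannot C-alkylate, and the chelated second OH does not react. It makes no compound outside the list: none F0.

## Further compounds

F1 | step 3 | (E)-3-(dimethylamino)-1-[2-hydroxy-4-methoxy-6-(3-methylbut-2-en-1-yloxy)phenyl]prop-2-en-1-one | CN(C)/C=C/C(=O)c1c(O)cc(OC)cc1OCC=C(C)C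
F2 | step 3 | 7-methoxy-5-(3-methylbut-2-en-1-yloxy)-4H-chromen-4-one | O=c1ccoc2cc(OC)cc(OCC=C(C)C)c12
F3 | step 4 | (2S)-5-hydroxy-7-methoxy-2-(3,4,5-trimethoxyphenyl)-2,3-dihydro-4H-chromen-4-one | COc1cc2c(c(O)c1)C(=O)C[C@@H](c1cc(OC)c(OC)c(OC)c1)O2
F4 | step 4 | (2S)-5-hydroxy-6-iodo-7-methoxy-2-(3,4,5-trimethoxyphenyl)-2,3-dihydro-4H-chromen-4-one | COc1cc2c(c(O)c1I)C(=O)C[C@@H](c1cc(OC)c(OC)c(OC)c1)O2
F0 | step 1 | none | none
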